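**Remark on numbering.** Daucane numbering is used for the bicyclic carbons: C1 (quaternary, angular methyl), C2, C3, C4 (isopropyl, OH), C5 (ring-fusion CH), C6, C7, C8 (methyl), C9, C10. β is the face of the C1 methyl, α the opposite face. The target is 1β-methyl, 2α-OAc, 4β-OH/4α-isopropyl, 5α-H, 6α-vanilloyloxy, 8α,9α-epoxide (1R,2S,4R,5S,6S,8R,9S). Compounds 1 and 18 and all reagents are assumed to be purchased.

## Analysis of the target

The target is a daucane: a five-membered ring (C1–C5) trans-fused through the C1–C5 bond to a seven-membered ring (C5, C6, C7, C8, C9, C10, C1), with seven stereocentres (C1, C2, C4, C5, C6, C8, C9). The angular methyl on quaternary C1 and the tertiary hydroxyl on C4 lie on the β face. H5, the C2 acetate, the C6 vanillate and the epoxide oxygen lie on the α face, so both secondary oxygens are 1,3-anti to the C4 hydroxyl and the C6 oxygen is homoallylic to C8–C9. The feature that invites the key move sits in the seven-membered ring: the oxygen-bearing C6 and the epoxidized C8–C9 bond are separated only by the methylene C7. The ring is therefore a latent cyclohepta-1,4-diene (C5=C6–O enol ether plus C8=C9) whose remaining sp3 pair is C10 and the quaternary C1. That is the product pattern of a divinylcyclopropane rearrangement in which C7 is the cyclopropane methylene and C1–C10 is the new bond. Sensitive groups are the acid-labile trisubstituted epoxide (which faces the C4 hydroxyl across the ring), two different esters on two similar secondary alcohols, a free guaiacol-type phenol, and on the way a β-hydroxy ketone that is also β,γ-unsaturated (retro-aldol, dehydration, conjugation). The hard points are quaternary C1 between the C2 and C5 stereocentres of a trans-fused 5–7 system, a seven-membered ring with its double bond in one defined position, and the configuration and differentiation of C2–O and C6–O.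

## Retrosynthetic reasoning

**24 back to 17 + 18 (acyl and protecting-group level).** The phenol is freed last (24 from 23), and the acetate is placed on the 2α-alcohol 22. The C2 oxygen is carried through the route as a β-silyl ether because that configuration is needed earlier for stereocontrol. It is therefore corrected late: 22 comes from ketone 21 by hydride delivered from the C4 hydroxyl, and 21 from 20 and 19. The vanillate is attached to C6 first (19 from 17 + 18) while C2 is still silylated, so the two secondary alcohols never compete.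

**17 back to 15 (epoxide and C6 carbinol).** The epoxide oxygen is removed to give homoallylic alcohol 16, whose C6 hydroxyl delivers the oxidant to the α face. The C6 carbinol is traced to ketone 15, reduced by hydride delivered from the C4 hydroxyl. Three of the seven stereocentres (C2, C6 and the epoxide pair) are thus relayed from C4 and C6 instead of being built independently.

**15 back to 13 (C5–H).** The β-hydroxy ketone 15 is the hydrolysis product of the bicyclic silyl dienol ether 13. The forward step must protonate C5 on the α face and must avoid base, which would move C8=C9 into conjugation.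

**13 back to 12 (key disconnection).** The C1–C10 bond is cut and C6 is reconnected to C8, which contracts the seven-membered ring to a cyclopropane (C6, C7, C8) carrying two alkenyl groups. The cut is placed here because it removes the seven-membered ring and the quaternary centre together, and leaves C8=C9 and the C6 oxygen exactly where the target needs them. The C6–C8 bond is not in the target; it is made only to be broken. The forward reaction must deliver C10 to the α face of the cyclopentene carbon C1.

**12 back to 9 (C7).** Removing the methylene C7 gives the silyl dienol ether 11, which comes from ketone 9 through 10. The ketone has only one enolizable position, so the regiochemistry of 11 and of the methylene transfer is fixed.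

**9 back to 5 (C6–C8 and C5–C6).** The C6–C8 bond is cut to aldehyde 7 and a crotyl-metal reagent reacting through its γ-carbon (alcohol 8, then oxidation). The C5–C6 bond is cut to the alkenyl iodide 5 (through dianion 6) and a formyl donor.

**5 back to 1 (ring substituents and the purchased stereocentre).** The isopropyl group is removed from C4 to give iodoenone 4, the iodine is removed to give 3, and the C1 methyl is removed to give the commercial silyloxy-enone 1. The single purchased stereocentre (C2) controls C4 in step 3 and C1 in step 9, and is itself inverted at the end under control of C4.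

## Alternatives that were turned down

**Alternative 1:** ring-closing metathesis (the textbook route).
- Disconnection: the C8=C9 double bond, after stepwise assembly of a fully substituted cyclopentane.
- Forward key step: conjugate allylation of 3 anti to the silyloxy group with aldol capture of the enolate, isopropyl addition at C4, then metathesis of diene A1 with second-generation Grubbs catalyst to give 16.
- Why turned down: the ring closure forms one bond and no stereocentre, so C1, C4, C5 and C6 must each be set beforehand in separate additions. Quaternary C1 arises by conjugate addition to a β,β-disubstituted enone whose enolate has a silyloxy leaving group in the β-position, which invites elimination. The aldol sets C6 under weak control and uses an aldehyde prone to conjugation. It is kept only as a fallback.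

**Alternative 2:** intramolecular Buchner ring expansion of an arene.
- Disconnection: C1–C5 and C1–C10, with the seven-membered ring derived from a benzene ring.
- Forward key step: diazoketone A2 with Rh2(OAc)4; cyclopropanation of the C5–C10 arene bond and electrocyclic opening of the norcaradiene give azulenone A3. This forms both rings, quaternary C1, the C2 carbonyl, the C6 oxygen (as a methyl enol ether) and the C8 methyl in one step.
- Why turned down: the tertiary benzylic carbinol C4 would have to be made enantioselectively from a hindered aryl isopropyl ketone, and it would then have to steer the carbene face through a small difference between a silyloxy and an isopropyl group. Insertion of the carbene into the isopropyl methine C–H (1,5) and attack at the methoxy-bearing ortho bond compete. A3 is a cycloheptatriene with two double bonds too many; it is acid-labile and needs a 1,6-reduction in addition to the same C5 protonation, so no steps are saved.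

**Alternative 3:** rhodium-catalysed [5+2] cycloaddition of a vinylcyclopropane with a tethered alkene.
- Disconnection: C1–C5 and C9–C10, both rings formed at once.
- Forward key step: ene-vinylcyclopropane A4 with [Rh(CO)2Cl]2 gives the bicyclic alkene A5.
- Why turned down: cycloadditions of this kind give the cis ring fusion, which is wrong at C5. The new double bond is C6=C7, so C6 carries no oxygen and C8=C9 is absent; allylic oxidation and a separate introduction of the C8–C9 unsaturation would be needed. The C8 methyl would have to sit on the cyclopropane, which makes the direction of ring cleavage uncertain. The 1,1-disubstituted alkene required for quaternary C1 is the least reactive partner.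

Key step: step 9

## Route

Step 1
Reactants: 1 (4R)-4-[(tert-butyldimethylsilyl)oxy]cyclopent-2-en-1-one
Product: 3 (4R)-4-[(tert-butyldimethylsilyl)oxy]-3-methylcyclopent-2-en-1-one, via lithium enolate 2 (not isolated)
Conditions: Me2CuLi (from MeLi, CuI), Et2O, −78 °C; then PhS(Cl)=N-t-Bu, THF, −78 °C
Reagents that add atoms: lithium dimethylcuprate, [Li+].C[Cu-]C
Why: Cuprate conjugate addition anti to the silyloxy group gives enolate 2, which at −78 °C does not eliminate silanolate and is dehydrogenated in the same flask (Mukaiyama dehydrogenation: sulfenylation at the α-carbon, then syn-elimination); the methyl-bearing carbon becomes sp2, so only the purchased stereocentre remains.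

Step 2
Reactants: 3 (4R)-4-[(tert-butyldimethylsilyl)oxy]-3-methylcyclopent-2-en-1-one
Product: 4 (4R)-4-[(tert-butyldimethylsilyl)oxy]-2-iodo-3-methylcyclopent-2-en-1-one
Conditions: I2, pyridine, CH2Cl2, 0 °C to rt
Reagents that add atoms: iodine, II
Why: α-Iodination of an enone by iodine/pyridine (conjugate addition of pyridine, iodination, elimination, a Baylis–Hillman-type manifold); the weak base should leave the β-silyloxy ketone intact.

Step 3
Reactants: 4 (4R)-4-[(tert-butyldimethylsilyl)oxy]-2-iodo-3-methylcyclopent-2-en-1-one
Product: 5 (1R,4R)-4-[(tert-butyldimethylsilyl)oxy]-2-iodo-3-methyl-1-(propan-2-yl)cyclopent-2-en-1-ol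
Conditions: i-PrLi, CeCl3, THF, −78 °C; aq. NH4Cl
Reagents that add atoms: isopropyllithium, [Li]C(C)C
Why: Organocerium 1,2-addition: the low basicity suppresses enolization, β-elimination and iodine–metal exchange; attack anti to the silyloxy group across the ring should place isopropyl α and hydroxyl β (C4 set by relay from C2).

Step 4
Reactants: 5 (1R,4R)-4-[(tert-butyldimethylsilyl)oxy]-2-iodo-3-methyl-1-(propan-2-yl)cyclopent-2-en-1-ol
Product: 7 (3R,5R)-3-[(tert-butyldimethylsilyl)oxy]-5-hydroxy-2-methyl-5-(propan-2-yl)cyclopent-1-ene-1-carbaldehyde, via dilithio species 6 (not isolated)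
Conditions: MeLi (1 equiv), then t-BuLi (2 equiv), Et2O, −78 °C; DMF, −78 to 0 °C; aq. NH4Cl
Reagents that add atoms: N,N-dimethylformamide, CN(C)C=O
Why: Deprotonation of the hydroxyl, iodine–lithium exchange and formylation of the alkenyllithium; β-elimination of the alkoxide is impossible because it would give a cyclic allene.

Step 5
Reactants: 7 (3R,5R)-3-[(tert-butyldimethylsilyl)oxy]-5-hydroxy-2-methyl-5-(propan-2-yl)cyclopent-1-ene-1-carbaldehyde
Product: 8 (1R,4R)-4-[(tert-butyldimethylsilyl)oxy]-2-(1-hydroxy-2-methylbut-3-en-1-yl)-3-methyl-1-(propan-2-yl)cyclopent-2-en-1-ol (mixture of side-chain diastereomers)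
Conditions: crotylmagnesium chloride (3 equiv), THF, −78 °C; aq. NH4Cl
Reagents that add atoms: crotylmagnesium chloride (but-2-en-1-ylmagnesium chloride), C/C=C/C[Mg]Cl
Why: Allylmetal addition through a six-membered transition state joins C6 to the γ-carbon of the crotyl unit and gives the branched homoallylic alcohol; both new centres are erased later (C6 is oxidized, C8 is enolized).

Step 6
Reactants: 8 (1R,4R)-4-[(tert-butyldimethylsilyl)oxy]-2-(1-hydroxy-2-methylbut-3-en-1-yl)-3-methyl-1-(propan-2-yl)cyclopent-2-en-1-ol
Product: 9 1-[(3R,5R)-3-[(tert-butyldimethylsilyl)oxy]-5-hydroxy-2-methyl-5-(propan-2-yl)cyclopent-1-en-1-yl]-2-methylbut-3-en-1-one (both epimers at the α-carbon)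
Conditions: Dess–Martin periodinane, NaHCO3, CH2Cl2, 0 °C
Reagents that add atoms: none
Why: Dess–Martin oxidation of the secondary allylic alcohol; the tertiary alcohol is inert and the buffered, base-free medium should keep the β,γ-double bond out of conjugation.

Step 7
Reactants: 9 1-[(3R,5R)-3-[(tert-butyldimethylsilyl)oxy]-5-hydroxy-2-methyl-5-(propan-2-yl)cyclopent-1-en-1-yl]-2-methylbut-3-en-1-one
Product: 11 (3R,5R)-3-[(tert-butyldimethylsilyl)oxy]-2-methyl-1-[2-methyl-1-[(triethylsilyl)oxy]buta-1,3-dien-1-yl]-5-(propan-2-yl)-5-[(triethylsilyl)oxy]cyclopent-1-ene (E/Z mixture at the enol ether), via mono-silylated ketone 10 (not isolated)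
Conditions: TESOTf (3 equiv), Et3N (5 equiv), CH2Cl2, −78 to 0 °C
Reagents that add atoms: triethylsilyl trifluoromethanesulfonate, CC[Si](CC)(CC)OS(=O)(=O)C(F)(F)F
Why: Silylation of the tertiary hydroxyl, then soft enolization of ketone 10; the only α-hydrogen (on C8, also allylic) is removed, so a single regioisomeric 2-silyloxydiene forms, and its geometry does not matter (see step 9).

Step 8
Reactants: 11 (3R,5R)-3-[(tert-butyldimethylsilyl)oxy]-2-methyl-1-[2-methyl-1-[(triethylsilyl)oxy]buta-1,3-dien-1-yl]-5-(propan-2-yl)-5-[(triethylsilyl)oxy]cyclopent-1-ene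
Product: 12 (3R,5R)-3-[(tert-butyldimethylsilyl)oxy]-1-[2-ethenyl-2-methyl-1-[(triethylsilyl)oxy]cyclopropyl]-2-methyl-5-(propan-2-yl)-5-[(triethylsilyl)oxy]cyclopent-1-ene (mixture of cyclopropane stereoisomers)
Conditions: Et2Zn, CH2I2, toluene, 0 °C; pyridine quench
Reagents that add atoms: diiodomethane, ICI
Why: Simmons–Smith cyclopropanation (Furukawa variant): the electrophilic zinc carbenoid should choose the most electron-rich double bond, the silyl enol ether, over the terminal vinyl group and the shielded tetrasubstituted ring alkene; this brings in C7 and the temporary C6–C8 bond.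

Step 9
Reactants: 12 (3R,5R)-3-[(tert-butyldimethylsilyl)oxy]-1-[2-ethenyl-2-methyl-1-[(triethylsilyl)oxy]cyclopropyl]-2-methyl-5-(propan-2-yl)-5-[(triethylsilyl)oxy]cyclopent-1-ene
Product: 13 2β-[(tert-butyldimethylsilyl)oxy]-4β,6-bis[(triethylsilyl)oxy]dauca-5,8-diene
Conditions: toluene (degassed), Et3N (trace), BHT (trace), sealed tube, 120 °C
Reagents that add atoms: none
Why: Thermal [3,3]-sigmatropic (Cope) rearrangement of a cis-1,2-dialkenylcyclopropane through the boat transition state; the closest known type is the silyloxy-divinylcyclopropane to cycloheptadiene rearrangement, driven by release of ring strain and ending in a silyl enol ether that cannot revert. The seven-membered ring closes by formation of C1–C10 with concerted cleavage of the temporary C6–C8 bond (ring enlargement from three to seven, C7 becoming the methylene between the two new double bonds), so C8=C9 and the C5=C6 enol ether appear exactly where the target has the epoxide and the C6 oxygen. Stereoisomers of 12 with trans alkenyl groups, or with the wrong cyclopropane face toward the ring, should enter the same manifold by reversible homolysis of the C6–C8 bond, which is flanked by silyloxy and alkenyl on C6 and by methyl and vinyl on C8 (one-centre epimerization, a Curtin–Hammett situation). The only new stereocentre is quaternary C1: the vinyl terminus C10 should add to the cyclopentene face anti to the silyl ether on the neighbouring C2, the α face, which leaves the methyl β. The step needs this facial selectivity and it needs the Cope pathway to win over the homodienyl 1,5-hydrogen shift and the vinylcyclopropane to cyclopentene rearrangement; the first rests on the β-silyloxy group directly beside the reacting carbon, the second on the lower barrier of the boat Cope and on the fully substituted receiving carbon, which disfavours hydrogen transfer. The methyl on C1 points inward in the boat and the bond forms at a tetrasubstituted alkene carbon, hence the elevated temperature.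

Step 10
Reactants: 13 2β-[(tert-butyldimethylsilyl)oxy]-4β,6-bis[(triethylsilyl)oxy]dauca-5,8-diene
Product: 15 2β-[(tert-butyldimethylsilyl)oxy]-4β-hydroxy-5α-dauc-8-en-6-one, via silyloxy ketone 14 (not isolated)
Conditions: HF·pyridine, pyridine, THF, −20 to 0 °C
Reagents that add atoms: none
Why: Protodesilylation cleaves the enol ether first; C5 should be protonated on the α face, anti to the pseudoaxial C1 methyl (axial attack leading directly to the staggered trans-fused ketone) with the β face further screened by the C4 silyl ether, and the acidic, base-free medium avoids conjugation of C8=C9 and retro-aldol; the tertiary triethylsilyl ether then falls while the hindered secondary TBS ether should survive.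

Step 11
Reactants: 15 2β-[(tert-butyldimethylsilyl)oxy]-4β-hydroxy-5α-dauc-8-en-6-one
Product: 16 2β-[(tert-butyldimethylsilyl)oxy]-5α-dauc-8-ene-4β,6α-diol
Conditions: Me4NBH(OAc)3, MeCN/AcOH, −30 °C
Reagents that add atoms: none
Why: Evans–Saksena reduction: the C4 hydroxyl exchanges onto boron and delivers hydride intramolecularly to the β face of the C6 ketone, which should give the 6α-alcohol (anti-1,3-diol).

Step 12
Reactants: 16 2β-[(tert-butyldimethylsilyl)oxy]-5α-dauc-8-ene-4β,6α-diol
Product: 17 2β-[(tert-butyldimethylsilyl)oxy]-8α,9α-epoxy-5α-daucane-4β,6α-diol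
Conditions: VO(acac)2 (cat.), t-BuOOH, CH2Cl2, 0 °C to rt
Reagents that add atoms: tert-butyl hydroperoxide, CC(C)(C)OO
Why: Vanadium-catalysed epoxidation directed by the homoallylic C6 hydroxyl delivers oxygen to the α face of C8=C9, the face also favoured sterically (anti to the angular methyl).

Step 13
Reactants: 17 2β-[(tert-butyldimethylsilyl)oxy]-8α,9α-epoxy-5α-daucane-4β,6α-diol; 18 4-(benzyloxy)-3-methoxybenzoic acid
Product: 19 2β-[(tert-butyldimethylsilyl)oxy]-8α,9α-epoxy-4β-hydroxy-5α-daucan-6α-yl 4-(benzyloxy)-3-methoxybenzoate
Conditions: EDC·HCl, DMAP, CH2Cl2, rt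
Reagents that add atoms: none
Why: Steglich esterification of the only secondary hydroxyl; the tertiary C4 hydroxyl does not acylate and the epoxide tolerates the neutral conditions.

Step 14
Reactants: 19 2β-[(tert-butyldimethylsilyl)oxy]-8α,9α-epoxy-4β-hydroxy-5α-daucan-6α-yl 4-(benzyloxy)-3-methoxybenzoate
Product: 20 8α,9α-epoxy-2β,4β-dihydroxy-5α-daucan-6α-yl 4-(benzyloxy)-3-methoxybenzoate
Conditions: TBAF, AcOH (1:1), THF, 40 °C
Reagents that add atoms: none
Why: Fluoride cleavage of the hindered secondary silyl ether; buffering with acetic acid should protect the aryl ester and keep the C4 alkoxide from attacking the epoxide.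

Step 15
Reactants: 20 8α,9α-epoxy-2β,4β-dihydroxy-5α-daucan-6α-yl 4-(benzyloxy)-3-methoxybenzoate
Product: 21 8α,9α-epoxy-4β-hydroxy-2-oxo-5α-daucan-6α-yl 4-(benzyloxy)-3-methoxybenzoate
Conditions: Dess–Martin periodinane, NaHCO3, CH2Cl2, rt
Reagents that add atoms: none
Why: Dess–Martin oxidation of the single secondary alcohol; no α-stereocentre can be lost because C1 is quaternary.

Step 16
Reactants: 21 8α,9α-epoxy-4β-hydroxy-2-oxo-5α-daucan-6α-yl 4-(benzyloxy)-3-methoxybenzoate
Product: 22 8α,9α-epoxy-2α,4β-dihydroxy-5α-daucan-6α-yl 4-(benzyloxy)-3-methoxybenzoate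
Conditions: Me4NBH(OAc)3, MeCN/AcOH, −30 to −10 °C
Reagents that add atoms: none
Why: Evans–Saksena reduction across the five-membered ring: the β-oriented C4 hydroxyl delivers hydride to the β face of the C2 ketone, which should give the trans-1,3-diol (2α-alcohol) and so correct the configuration that had to be β for steps 3 and 9.

Step 17
Reactants: 22 8α,9α-epoxy-2α,4β-dihydroxy-5α-daucan-6α-yl 4-(benzyloxy)-3-methoxybenzoate
Product: 23 2α-acetoxy-8α,9α-epoxy-4β-hydroxy-5α-daucan-6α-yl 4-(benzyloxy)-3-methoxybenzoate
Conditions: Ac2O, Et3N, DMAP (cat.), CH2Cl2, rt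
Reagents that add atoms: acetic anhydride, CC(=O)OC(C)=O
Why: DMAP-catalysed acetylation of the secondary alcohol; the hindered tertiary alcohol should stay free at room temperature.

Step 18
Reactants: 23 2α-acetoxy-8α,9α-epoxy-4β-hydroxy-5α-daucan-6α-yl 4-(benzyloxy)-3-methoxybenzoate
Product: 24 2α-acetoxy-8α,9α-epoxy-4β-hydroxy-5α-daucan-6α-yl 4-hydroxy-3-methoxybenzoate
Conditions: H2 (1 atm), Pd/C, EtOAc, rt
Reagents that add atoms: none
Why: Hydrogenolysis of the benzyl aryl ether; the trialkyl-substituted epoxide and both esters should be inert under these neutral conditions, and no alkene remains.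

## Compound list

1 | (4R)-4-[(tert-butyldimethylsilyl)oxy]cyclopent-2-en-1-one | O=C1C=C[C@H](O[Si](C)(C)C(C)(C)C)C1 | starting material
2 | lithium (3R,4R)-4-[(tert-butyldimethylsilyl)oxy]-3-methylcyclopent-1-en-1-olate (methyl trans to silyloxy) | [Li+].[O-]C1=C[C@@H](C)[C@H](O[Si](C)(C)C(C)(C)C)C1 | intermediate
3 | (4R)-4-[(tert-butyldimethylsilyl)oxy]-3-methylcyclopent-2-en-1-one | O=C1C=C(C)[C@H](O[Si](C)(C)C(C)(C)C)C1 | intermediate
4 | (4R)-4-[(tert-butyldimethylsilyl)oxy]-2-iodo-3-methylcyclopent-2-en-1-one | O=C1C(I)=C(C)[C@H](O[Si](C)(C)C(C)(C)C)C1 | intermediate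
5 | (1R,4R)-4-[(tert-butyldimethylsilyl)oxy]-2-iodo-3-methyl-1-(propan-2-yl)cyclopent-2-en-1-ol (hydroxyl cis to silyloxy) | CC(C)[C@@]1(O)C(I)=C(C)[C@H](O[Si](C)(C)C(C)(C)C)C1 | intermediate
6 | dilithio derivative of 5 (alkenyllithium at the former C–I carbon, lithium alkoxide) | CC(C)[C@@]1(O[Li])C([Li])=C(C)[C@H](O[Si](C)(C)C(C)(C)C)C1 | intermediate
7 | (3R,5R)-3-[(tert-butyldimethylsilyl)oxy]-5-hydroxy-2-methyl-5-(propan-2-yl)cyclopent-1-ene-1-carbaldehyde | CC(C)[C@@]1(O)C(C=O)=C(C)[C@H](O[Si](C)(C)C(C)(C)C)C1 | intermediate
8 | (1R,4R)-4-[(tert-butyldimethylsilyl)oxy]-2-(1-hydroxy-2-methylbut-3-en-1-yl)-3-methyl-1-(propan-2-yl)cyclopent-2-en-1-ol (mixture of side-chain diastereomers) | CC(C)[C@@]1(O)C(C(O)C(C)C=C)=C(C)[C@H](O[Si](C)(C)C(C)(C)C)C1 | intermediate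
9 | 1-[(3R,5R)-3-[(tert-butyldimethylsilyl)oxy]-5-hydroxy-2-methyl-5-(propan-2-yl)cyclopent-1-en-1-yl]-2-methylbut-3-en-1-one (both α-epimers) | CC(C)[C@@]1(O)C(C(=O)C(C)C=C)=C(C)[C@H](O[Si](C)(C)C(C)(C)C)C1 | intermediate
10 | 1-[(3R,5R)-3-[(tert-butyldimethylsilyl)oxy]-2-methyl-5-(propan-2-yl)-5-[(triethylsilyl)oxy]cyclopent-1-en-1-yl]-2-methylbut-3-en-1-one | CC(C)[C@@]1(O[Si](CC)(CC)CC)C(C(=O)C(C)C=C)=C(C)[C@H](O[Si](C)(C)C(C)(C)C)C1 | intermediate
11 | (3R,5R)-3-[(tert-butyldimethylsilyl)oxy]-2-methyl-1-[2-methyl-1-[(triethylsilyl)oxy]buta-1,3-dien-1-yl]-5-(propan-2-yl)-5-[(triethylsilyl)oxy]cyclopent-1-ene (E/Z mixture) | CC(C)[C@@]1(O[Si](CC)(CC)CC)C(C(O[Si](CC)(CC)CC)=C(C)C=C)=C(C)[C@H](O[Si](C)(C)C(C)(C)C)C1 | intermediate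
12 | (3R,5R)-3-[(tert-butyldimethylsilyl)oxy]-1-[2-ethenyl-2-methyl-1-[(triethylsilyl)oxy]cyclopropyl]-2-methyl-5-(propan-2-yl)-5-[(triethylsilyl)oxy]cyclopent-1-ene (mixture of cyclopropane stereoisomers) | CC(C)[C@@]1(O[Si](CC)(CC)CC)C(C2(O[Si](CC)(CC)CC)CC2(C)C=C)=C(C)[C@H](O[Si](C)(C)C(C)(C)C)C1 | intermediate
13 | 2β-[(tert-butyldimethylsilyl)oxy]-4β,6-bis[(triethylsilyl)oxy]dauca-5,8-diene (1β-methyl, 4α-isopropyl) | CC[Si](CC)(CC)OC1=C2[C@](O[Si](CC)(CC)CC)(C(C)C)C[C@@H](O[Si](C)(C)C(C)(C)C)[C@]2(C)CC=C(C)C1 | intermediate
14 | 2β-[(tert-butyldimethylsilyl)oxy]-4β-[(triethylsilyl)oxy]-5α-dauc-8-en-6-one | O=C2CC(C)=CC[C@@]3(C)[C@H](O[Si](C)(C)C(C)(C)C)C[C@@](O[Si](CC)(CC)CC)(C(C)C)[C@H]23 | intermediate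
15 | 2β-[(tert-butyldimethylsilyl)oxy]-4β-hydroxy-5α-dauc-8-en-6-one | O=C2CC(C)=CC[C@@]3(C)[C@H](O[Si](C)(C)C(C)(C)C)C[C@@](O)(C(C)C)[C@H]23 | intermediate
16 | 2β-[(tert-butyldimethylsilyl)oxy]-5α-dauc-8-ene-4β,6α-diol | O[C@H]2CC(C)=CC[C@@]3(C)[C@H](O[Si](C)(C)C(C)(C)C)C[C@@](O)(C(C)C)[C@H]23 | intermediate
17 | 2β-[(tert-butyldimethylsilyl)oxy]-8α,9α-epoxy-5α-daucane-4β,6α-diol | O[C@H]2C[C@@]3(C)O[C@H]3C[C@@]3(C)[C@H](O[Si](C)(C)C(C)(C)C)C[C@@](O)(C(C)C)[C@H]23 | intermediate
18 | 4-(benzyloxy)-3-methoxybenzoic acid | COc1cc(C(=O)O)ccc1OCc1ccccc1 | starting material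
19 | 2β-[(tert-butyldimethylsilyl)oxy]-8α,9α-epoxy-4β-hydroxy-5α-daucan-6α-yl 4-(benzyloxy)-3-methoxybenzoate | COc1cc(C(=O)O[C@H]2C[C@@]3(C)O[C@H]3C[C@@]3(C)[C@H](O[Si](C)(C)C(C)(C)C)C[C@@](O)(C(C)C)[C@H]23)ccc1OCc1ccccc1 | intermediate
20 | 8α,9α-epoxy-2β,4β-dihydroxy-5α-daucan-6α-yl 4-(benzyloxy)-3-methoxybenzoate | COc1cc(C(=O)O[C@H]2C[C@@]3(C)O[C@H]3C[C@@]3(C)[C@H](O)C[C@@](O)(C(C)C)[C@H]23)ccc1OCc1ccccc1 | intermediate
21 | 8α,9α-epoxy-4β-hydroxy-2-oxo-5α-daucan-6α-yl 4-(benzyloxy)-3-methoxybenzoate | COc1cc(C(=O)O[C@H]2C[C@@]3(C)O[C@H]3C[C@@]3(C)C(=O)C[C@@](O)(C(C)C)[C@H]23)ccc1OCc1ccccc1 | intermediate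
22 | 8α,9α-epoxy-2α,4β-dihydroxy-5α-daucan-6α-yl 4-(benzyloxy)-3-methoxybenzoate | COc1cc(C(=O)O[C@H]2C[C@@]3(C)O[C@H]3C[C@@]3(C)[C@@H](O)C[C@@](O)(C(C)C)[C@H]23)ccc1OCc1ccccc1 | intermediate
23 | 2α-acetoxy-8α,9α-epoxy-4β-hydroxy-5α-daucan-6α-yl 4-(benzyloxy)-3-methoxybenzoate | COc1cc(C(=O)O[C@H]2C[C@@]3(C)O[C@H]3C[C@@]3(C)[C@@H](OC(C)=O)C[C@@](O)(C(C)C)[C@H]23)ccc1OCc1ccccc1 | intermediate
24 | 2α-acetoxy-8α,9α-epoxy-4β-hydroxy-5α-daucan-6α-yl 4-hydroxy-3-methoxybenzoate (1R,2S,4R,5S,6S,8R,9S) | COc1cc(C(=O)O[C@H]2C[C@@]3(C)O[C@H]3C[C@@]3(C)[C@@H](OC(C)=O)C[C@@](O)(C(C)C)[C@H]23)ccc1O | target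

## Step count and least certain steps

Total step count: 18. Longest linear sequence: 18 steps (1 to 24); acid 18 is purchased and enters at step 13.

**Step 9 (key step).** The most likely failure is loss of facial control at C1. If epimerization of the cyclopropane through C6–C8 homolysis is slower than rearrangement of the mismatched cis isomer, C10 is delivered partly to the β face. The trans isomers may also drain into the homodienyl hydrogen shift. The α face carries the C4 isopropyl group, so the bias rests on the C2 silyl ether alone. The fallback abandons the cyclopropane and builds the bicycle stepwise from 3. Hosomi–Sakurai conjugate allylation (allyltrimethylsilane, TiCl4, −78 °C) anti to the silyloxy group, with aldol capture of the titanium enolate by 3-methylbut-3-enal, gives the aldol ketone F1. Organocerium addition of the isopropyl group, anti to the new side chain, gives the diene diol F2. Ring-closing metathesis with second-generation Grubbs catalyst closes C8=C9 to the bicyclic diol F3 (both C6 epimers). Dess–Martin oxidation of its secondary hydroxyl comes back to the route at 15.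

**Step 8.** The most likely failure is slow methylene transfer to the crowded tetrasubstituted enol ether, so that the carbenoid attacks the terminal vinyl group instead, or opening of the silyloxycyclopropane by the zinc iodide formed. The fallback sets out from 9 and changes the nucleophile from a neutral enol ether to a metal enolate. The lithium dienolate–alkoxide (LiHMDS, THF, −78 °C) is treated with the samarium carbenoid from Sm metal and CH2I2, which is bound to the enolate oxygen and delivered to the enolate double bond. This gives the cyclopropanol F4, which is silylated on both hydroxyls with TESOTf/2,6-lutidine at low temperature and comes back at 12.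

**Step 10.** The most likely failure is protonation of C5 from the β face, which gives the cis-fused ketone. It cannot be repaired afterwards by base, because enolization would move C8=C9 into conjugation and the β-hydroxy ketone would undergo retro-aldol. The fallback replaces substrate control by reagent control. Enol ether 13 is protonated at −78 °C with a chiral Lewis-acid-assisted Brønsted acid (BINOL·SnCl4, enantiomer chosen to match), which selects the face of the enol ether. This comes back at 14 and makes no new compound F0.

**Step 16.** The most likely failure is slow intramolecular hydride delivery to the neopentyl ketone. The epoxide would then have time to open in the acetic acid medium, by acetolysis or by transannular attack of the C4 hydroxyl. The fallback avoids ketone 21 and the acidic medium. Alcohol 20 is inverted directly by a Mitsunobu reaction with acetic acid (PPh3, DIAD, toluene), which installs the 2α-acetate with inversion under neutral conditions. This comes back at 23 and makes no new compound F0.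

## Further compounds

F1 | step 9 | 3α-allyl-4β-[(tert-butyldimethylsilyl)oxy]-2β-(1-hydroxy-3-methylbut-3-en-1-yl)-3β-methylcyclopentan-1-one (allyl trans to silyloxy, side chain trans to allyl, carbinol centre as a mixture) | C=CC[C@@]1(C)[C@H](O[Si](C)(C)C(C)(C)C)CC(=O)[C@@H]1C(O)CC(C)=C
F2 | step 9 | tertiary alcohol from isopropyl addition to F1: 3α-allyl-4β-[(tert-butyldimethylsilyl)oxy]-2β-(1-hydroxy-3-methylbut-3-en-1-yl)-3β-methyl-1α-(propan-2-yl)cyclopentan-1β-ol (carbinol centre of the side chain as a mixture) | C=CC[C@@]1(C)[C@H](O[Si](C)(C)C(C)(C)C)C[C@@](O)(C(C)C)[C@@H]1C(O)CC(C)=C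
F3 | step 9 | 2β-[(tert-butyldimethylsilyl)oxy]-5α-dauc-8-ene-4β,6-diol (both C6 epimers) | OC2CC(C)=CC[C@@]3(C)[C@H](O[Si](C)(C)C(C)(C)C)C[C@@](O)(C(C)C)[C@H]23
F4 | step 8 | 1-[(3R,5R)-3-[(tert-butyldimethylsilyl)oxy]-5-hydroxy-2-methyl-5-(propan-2-yl)cyclopent-1-en-1-yl]-2-ethenyl-2-methylcyclopropan-1-ol (mixture of cyclopropane stereoisomers) | CC(C)[C@@]1(O)C(C2(O)CC2(C)C=C)=C(C)[C@H](O[Si](C)(C)C(C)(C)C)C1
F0 | step 10 | none | none
F0 | step 16 | none | none
A1 | alternative 1 | metathesis diene: 3α-allyl-4β-[(tert-butyldimethylsilyl)oxy]-2β-[(1S)-1-hydroxy-3-methylbut-3-en-1-yl]-3β-methyl-1α-(propan-2-yl)cyclopentan-1β-ol | C=CC[C@@]1(C)[C@H](O[Si](C)(C)C(C)(C)C)C[C@@](O)(C(C)C)[C@@H]1[C@@H](O)CC(C)=C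
A2 | alternative 2 | (5R)-2-diazo-5-(2-methoxy-4-methylphenyl)-6-methyl-5-[(triethylsilyl)oxy]heptan-3-one | COc1cc(C)ccc1[C@](O[Si](CC)(CC)CC)(C(C)C)CC(=O)C(C)=[N+]=[N-]
A3 | alternative 2 | 6-methoxy-4β-[(triethylsilyl)oxy]dauca-5,7,9-trien-2-one (azulenone from ring expansion) | COC1=C2[C@](O[Si](CC)(CC)CC)(C(C)C)CC(=O)[C@]2(C)C=CC(C)=C1
A4 | alternative 3 | (3S,5R,6E)-3-[(tert-butyldimethylsilyl)oxy]-7-cyclopropyl-2-methyl-5-(propan-2-yl)-5-[(triethylsilyl)oxy]hepta-1,6-diene | C=C(C)[C@@H](O[Si](C)(C)C(C)(C)C)C[C@@](O[Si](CC)(CC)CC)(C(C)C)/C=C/C1CC1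
A5 | alternative 3 | cis-fused 2α-[(tert-butyldimethylsilyl)oxy]-4β-[(triethylsilyl)oxy]-14-nor-5β-dauc-6-ene | C2=CCCC[C@@]3(C)[C@@H](O[Si](C)(C)C(C)(C)C)C[C@@](O[Si](CC)(CC)CC)(C(C)C)[C@@H]23
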